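All runs are simulated for substances that don't exist; scatter was added.

Two questions stood before me, how much left-handed product each of these flasks holds at the end and what course those numbers take, and I kept my books in fractions of the charge, meaning the left-handed substrate and right-handed substrate together.

| setting | blue | green | Tuesday's | Saturday's | Friday's |
|---|---|---|---|---|---|
| left-handed substrate | 0.20 M | 0.20 M | 0.20 M | 0.20 M | 0.20 M |
| right-handed substrate | 0.20 M | 0.20 M | 0.20 M | 0.20 M | 0.20 M |
| solid reagent | 0.12 M | 0.12 M | 0.120 M | 0.120 M | 0.120 M |
| catalyst | 4.8 mM | 4.8 mM | 4.8 mM | 4.8 mM | 4.8 mM |
| added ligand | 7.4 mM | 17 mM | 10 mM | 15 mM | 25 mM |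
| remark | run made earlier | run made earlier |  |  |  |
| time |  |  | 10 min | 10 min | 10 min |

- blue (time / min: left-handed product / %, left-handed substrate / %): 0.667: 17.9, 33.6; 2.00: 22.7, 26.2; 3.00: 22.8, 26.4; 5.00: 22.9, 27.2; 8.00: 23.6, 26.5
- green (time / min: left-handed product / %, left-handed substrate / %): 1.33: 18.4, 31.9; 3.00: 20.0, 29.0; 4.00: 21.7, 28.6; 6.00: 21.7, 28.3; 8.00: 21.7, 28.2

(standard deviation of a reading: 0.5 percentage points)

1. amount of left-handed product at the end, in percent of the left-handed substrate and right-handed substrate together charged for Tuesday's, Saturday's, Friday's, in this order
2. the course of these numbers from the first flask to the last (rises all the way / falls all the way / falls, then rises / hardly changes / rises, then falls)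

- catalyst is single-handed; left-handed substrate and right-handed substrate are mirror images of each other, charged as a racemate, each of them at the stated concentration
- as a solid, counted per litre of solution: solid reagent
- the earlier runs were read with a standard deviation of 0.5 percentage points
- what may be going on: coupling partner + catalyst + left-handed substrate -> catalyst + left-handed product; coupling partner + catalyst + right-handed substrate -> catalyst + right-handed product; 2 coupling partner -> homo dimer; solid reagent <-> coupling partner; catalyst + added ligand <-> idle complex
- at the start none of the solid reagent is in solution
- "hardly changes" means that all values lie within two and a half points (for a concentration: within two and a half percent of the largest)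

The ledger opened with the solid reagent: each unit dissolves to one coupling partner and each coupling partner makes one product, so its whole charge stood for a cap of 30.0%, less than the left-handed substrate's own share, which made the solid reagent the limiting reagent. Product was the large entry, so I reckoned only the correction. The readings of the blue run levelled at 23.0% with left-handed substrate still reading 26.5%, so its leak, the cap less the left-handed product at the end, read 7 percentage points. The readings of the green run levelled at 21.7%, reached by 4.00 min where blue had needed 2.00 min, twice as long, and its leak read 8.3 points. The leak entries I expected were right-handed product and homo dimer, which swallows two coupling partners at a time.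

On a straight line in added ligand I put the leak at 7.4 points for Tuesday's flask and 9.4 points for Friday's, which leaves 22.6% and 20.6% of product. That span of 2 points stays under the 2.5 points of the margin, but only by about the scatter of one reading, 0.5 points, so my line alone could not separate the two words, and I committed to a fall all the way.

The forecast gave 22.6%, 21.9% and 20.5% and, where I had committed to a fall, called the course "hardly changes", while granting that “it is a slight monotonic decline”.

The flasks gave 22.9%, 22.0% and 20.3%, so the course falls all the way, over a span of 2.6 points, beyond the margin, under these equations:

    coupling partner + catalyst + left-handed substrate → catalyst + left-handed product (k = 64.4 M⁻² s⁻¹)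
    coupling partner + catalyst + right-handed substrate → catalyst + right-handed product (k = 0.774 M⁻² s⁻¹)
    2 coupling partner → homo dimer (k = 0.115 M⁻¹ s⁻¹)
    solid reagent ⇌ coupling partner, rate k4*(cs4 - [coupling partner]) while solid is left; crystals form when [coupling partner] > cs4 (solubility = 0.0690 M, k = 0.262 s⁻¹)
    catalyst + added ligand ⇌ idle complex (K = 72.0 M⁻¹, k = 15.8 M⁻¹ s⁻¹)

Tuesday's leak came to 7.1 points, and with the solid reagent at 0% the books close on it: homo dimer, two coupling partners each, holds 6.70% of the charge and right-handed product 0.367%. Friday's leak was 9.7 points, of which homo dimer held 9.42% and right-handed product 0.311%.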